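The route rests on reading the C6 hydroxyethyl chain and the neighbouring C7 hydroxyl of ring A as a reduced, ring-opened benzofuran-2(3H)-one. Cutting the CH2–CH2 bond and the O7–C bond leaves a C6 methylene ortho-quinone methide and a one-carbon isocyanide. In a single operation the key step joins these by a formal (4+1) annulation, forging the side-chain C–C bond and the O7–C bond of a temporary aminofuran at the carboxylic acid oxidation level. Its precursor is the C6 dimethylaminomethyl (Mannich) derivative of (2S)-8-prenylhomoeriodictyol, in which the C8 prenyl group blocks the only other nucleophilic position of ring A and C2 already carries the target configuration.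

Key step: step 6

Assumption: (2S)-homoeriodictyol is purchased as the single enantiomer, and the aminofuran is drawn as its amino tautomer although it may equilibrate with the neutral imino (iminolactone) form; both hydrolyse alike.

Step 1
Reactants: 1 (2S)-homoeriodictyol
Product: 2 (2S)-7,4′-di-O-acetylhomoeriodictyol
Conditions: Ac2O (2.1 equiv), pyridine, 0 °C → rt
Reagents that add atoms: acetic anhydride, CC(=O)OC(C)=O
Why: Pyridine-mediated O-acetylation of phenols: the 7- and 4′-hydroxyls react, whereas the 5-hydroxyl, held in a hydrogen bond to the C4 carbonyl, is far less nucleophilic and should stay free with two equivalents of anhydride in the cold, and the brief, weakly basic conditions should not open the pyranone ring.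

Step 2
Reactants: 2 (2S)-7,4′-di-O-acetylhomoeriodictyol; 3 prenyl alcohol
Product: 4 (2S)-7,4′-di-O-acetyl-5-O-prenylhomoeriodictyol
Conditions: PPh3, DIAD, THF, 0 °C → rt
Reagents that add atoms: none
Why: Mitsunobu etherification: the only free phenol (O5, acidic because it is conjugated to the C4 carbonyl) displaces the phosphonium-activated primary allylic alcohol by SN2 under neutral conditions, giving the unrearranged prenyl ether.

Step 3
Reactants: 4 (2S)-7,4′-di-O-acetyl-5-O-prenylhomoeriodictyol
Product: 7 (2S)-7,4′-di-O-acetyl-8-prenylhomoeriodictyol, via C6 ortho-dienone 5 (not isolated), via C8 para-dienone 6 (not isolated)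
Conditions: Eu(fod)3 (10 mol%), CHCl3, 60 °C
Reagents that add atoms: none
Why: Lewis-acid-catalysed aromatic para-Claisen–Cope rearrangement: chelation of Eu(fod)3 by the C4 carbonyl and O5 should speed the [3,3] shift of the ether to C6, the congested dienone 5 carrying the reversed prenyl unit should relieve strain by a Cope shift to C8, and enolisation of dienone 6 then restores ring A with a normal prenyl group para to O5 and a free 5-hydroxyl.

Step 4
Reactants: 7 (2S)-7,4′-di-O-acetyl-8-prenylhomoeriodictyol
Product: 8 (2S)-8-prenylhomoeriodictyol
Conditions: NH4OAc, MeOH–H2O (4:1), rt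
Reagents that add atoms: none
Why: Near-neutral transesterification of aryl acetates (NH4OAc-promoted methanolysis) should free both phenols without the alkoxide or hydroxide bases that open flavanones to chalcones, so C2 and the prenyl group are untouched.

Step 5
Reactants: 8 (2S)-8-prenylhomoeriodictyol; 9 Eschenmoser's salt
Product: 11 (2S)-6-(dimethylaminomethyl)-8-prenylhomoeriodictyol, via Mannich base hydroiodide 10 (not isolated)
Conditions: 9 (1.05 equiv), MeCN, 0 °C → rt; then aq NaHCO3
Reagents that add atoms: none
Why: Mannich aminomethylation by electrophilic aromatic substitution with a preformed iminium salt: C6 is the only unsubstituted carbon of the phloroglucinol-type ring A, which is far more nucleophilic than the guaiacol ring B, and the amine product itself buffers the HI released, so the prenyl group does not meet strong acid.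

Step 6
Reactants: 11 (2S)-6-(dimethylaminomethyl)-8-prenylhomoeriodictyol; 12 tert-butyl isocyanide
Product: 16 (2S)-linear 2-(tert-butylamino)furan-fused 8-prenylflavanone, via ortho-quinone methide 13 (not isolated), via nitrilium phenoxide 14 (not isolated), via iminolactone tautomer 15 (not isolated)
Conditions: 12 (5 equiv), 1,4-dioxane (0.02 M), 85 °C, slow N2 sweep through a reflux condenser
Reagents that add atoms: none
Why: Thermal retro-Mannich loss of dimethylamine from the phenoxide–ammonium zwitterion of 11 gives methide 13, and the isocyanide carbon adds to its exocyclic CH2 (a conjugate addition that re-aromatises ring A) to give nitrilium phenoxide 14, which closes to 15 and tautomerises to 16. This is the known formal (4+1) cycloaddition of ortho-quinone methides with isocyanides that furnishes 2-aminobenzofurans. The one ring formed, the furan, closes by 5-exo-dig attack of O7 on the nitrilium carbon. No stereocentre is created, and the existing C2 centre only has to survive, which the aprotic medium, the moderate temperature and the continuous removal of the volatile amine are meant to ensure. Site selectivity comes from the substrate: C8 carries the prenyl group, so a methide can arise only at C6, and the more acidic, non-chelated O7 should close because O5 is tied up in the hydrogen bond to the C4 carbonyl, while any closure through O5 would converge on the same diol after steps 7 and 8. Excess isocyanide and high dilution are used so that capture of 13 outruns its self-condensation and the alkylation of the nucleophilic furan C3 of 16 by a second methide.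

Step 7
Reactants: 16 (2S)-linear 2-(tert-butylamino)furan-fused 8-prenylflavanone (used crude, under N2)
Product: 19 (2S)-linear benzofuran-2(3H)-one-fused 8-prenylflavanone, via iminium chloride 17 (not isolated), via carbinolamine 18 (not isolated)
Conditions: 1 M aq HCl–THF (1:4), 0 °C → rt
Reagents that add atoms: water, O
Why: Acid hydrolysis of a cyclic imidate: the enamine-like furan is protonated at C3 to give iminium chloride 17, water adds to the iminium carbon to give carbinolamine 18, and in strong acid the protonated amine rather than the aryloxide is expelled, leaving the five-membered aryl lactone; because O7 stays acylated, the C8 prenyl group has no free ortho phenol with which to cyclise under the acid.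

Step 8
Reactants: 19 (2S)-linear benzofuran-2(3H)-one-fused 8-prenylflavanone
Product: 21 Laxiflorin, via arylacetaldehyde 20 (not isolated)
Conditions: LiBH4 (2 equiv, in portions), THF, −20 → 0 °C; then aq NH4Cl
Reagents that add atoms: none
Why: Chemoselective borohydride reduction of an activated ester: the lactone is an ester of a para-acyl phenol and thus the most electrophilic carbonyl present, whereas the C4 ketone is a vinylogous carboxylate once O5 is lithiated and even more so after the first hydride transfer has opened the ring to aldehyde 20 and the O7 phenoxide, so with limited hydride at low temperature the aldehyde should be reduced to the primary alcohol while the ketone and the C2 centre are left alone.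

Compound list
1 | (2S)-homoeriodictyol, (2S)-5,7-dihydroxy-2-(4-hydroxy-3-methoxyphenyl)chroman-4-one | COc1cc([C@@H]2CC(=O)c3c(O)cc(O)cc3O2)ccc1O | starting material
2 | (2S)-7,4′-di-O-acetylhomoeriodictyol (5-OH free) | COc1cc([C@@H]2CC(=O)c3c(O)cc(OC(C)=O)cc3O2)ccc1OC(C)=O | intermediate
3 | prenyl alcohol (3-methylbut-2-en-1-ol) | CC(C)=CCO | starting material
4 | (2S)-7,4′-di-O-acetyl-5-O-prenylhomoeriodictyol | COc1cc([C@@H]2CC(=O)c3c(OCC=C(C)C)cc(OC(C)=O)cc3O2)ccc1OC(C)=O | intermediate
5 | C6 ortho-dienone: (2S)-7-acetoxy-2-(4-acetoxy-3-methoxyphenyl)-6-(2-methylbut-3-en-2-yl)-2,3-dihydrochromene-4,5(6H)-dione, C6 configuration undefined, transient | COc1cc([C@@H]2CC(=O)C3=C(O2)C=C(OC(C)=O)C(C(C)(C)C=C)C3=O)ccc1OC(C)=O | intermediate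
6 | C8 para-dienone: (2S)-7-acetoxy-2-(4-acetoxy-3-methoxyphenyl)-8-prenyl-2,3-dihydrochromene-4,5(8H)-dione, C8 configuration undefined, transient | COc1cc([C@@H]2CC(=O)C3=C(O2)C(CC=C(C)C)C(OC(C)=O)=CC3=O)ccc1OC(C)=O | intermediate
7 | (2S)-7,4′-di-O-acetyl-8-prenylhomoeriodictyol | COc1cc([C@@H]2CC(=O)c3c(O)cc(OC(C)=O)c(CC=C(C)C)c3O2)ccc1OC(C)=O | intermediate
8 | (2S)-8-prenylhomoeriodictyol | COc1cc([C@@H]2CC(=O)c3c(O)cc(O)c(CC=C(C)C)c3O2)ccc1O | intermediate
9 | Eschenmoser's salt (N,N-dimethylmethyleneiminium iodide) | C=[N+](C)C.[I-] | starting material
10 | hydroiodide of (2S)-6-(dimethylaminomethyl)-8-prenylhomoeriodictyol, transient | COc1cc([C@@H]2CC(=O)c3c(O)c(C[NH+](C)C)c(O)c(CC=C(C)C)c3O2)ccc1O.[I-] | intermediate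
11 | (2S)-6-(dimethylaminomethyl)-8-prenylhomoeriodictyol | COc1cc([C@@H]2CC(=O)c3c(O)c(CN(C)C)c(O)c(CC=C(C)C)c3O2)ccc1O | intermediate
12 | tert-butyl isocyanide | CC(C)(C)[N+]#[C-] | starting material
13 | (2S)-C6-methylene ortho-quinone methide of 8-prenylhomoeriodictyol (C7 oxo form, 5-OH retained), transient | COc1cc([C@@H]2CC(=O)C3=C(O)C(=C)C(=O)C(CC=C(C)C)=C3O2)ccc1O | intermediate
14 | (2S)-nitrilium 7-phenoxide zwitterion (C6–CH2–C≡N+–tBu), transient | COc1cc([C@@H]2CC(=O)c3c(O)c(CC#[N+]C(C)(C)C)c([O-])c(CC=C(C)C)c3O2)ccc1O | intermediate
15 | (2S)-iminolactone tautomer: 2-(tert-butylimino)-2,3-dihydrofuran fused to ring A (O on C7, CH2 on C6), transient | COc1cc([C@@H]2CC(=O)c3c(O)c4c(c(CC=C(C)C)c3O2)OC(=NC(C)(C)C)C4)ccc1O | intermediate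
16 | (2S)-linear 2-(tert-butylamino)furan-fused 8-prenylflavanone (furan O on C7, furan CH on C6; 5-OH, 4′-OH, 3′-OMe) | COc1cc([C@@H]2CC(=O)c3c(O)c4cc(NC(C)(C)C)oc4c(CC=C(C)C)c3O2)ccc1O | intermediate
17 | (2S)-iminium chloride: N-protonated 2-(tert-butyliminio)-2,3-dihydrofuran fused to ring A (O on C7, CH2 on C6), transient | COc1cc([C@@H]2CC(=O)c3c(O)c4c(c(CC=C(C)C)c3O2)OC(=[NH+]C(C)(C)C)C4)ccc1O.[Cl-] | intermediate
18 | (2S)-carbinolamine: 2-hydroxy-2-(tert-butylamino)-2,3-dihydrofuran fused to ring A, carbinolamine carbon undefined, transient | COc1cc([C@@H]2CC(=O)c3c(O)c4c(c(CC=C(C)C)c3O2)OC(O)(NC(C)(C)C)C4)ccc1O | intermediate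
19 | (2S)-linear benzofuran-2(3H)-one-fused 8-prenylflavanone (lactone O on C7, CH2 on C6) | COc1cc([C@@H]2CC(=O)c3c(O)c4c(c(CC=C(C)C)c3O2)OC(=O)C4)ccc1O | intermediate
20 | (2S)-6-(2-oxoethyl)-8-prenylhomoeriodictyol, transient | COc1cc([C@@H]2CC(=O)c3c(O)c(CC=O)c(O)c(CC=C(C)C)c3O2)ccc1O | intermediate
21 | Laxiflorin, (2S)-6-(2-hydroxyethyl)-8-prenylhomoeriodictyol | COc1cc([C@@H]2CC(=O)c3c(O)c(CCO)c(O)c(CC=C(C)C)c3O2)ccc1O | target

Total step count: 8. Longest linear sequence: 8 steps (1 → 21).

Steps most likely to fail

Step 6. Loss of dimethylamine may need a temperature at which base-mediated opening of the pyranone ring erodes the C2 configuration, and self-condensation of the methide or alkylation of the product at the furan C3 may outrun isocyanide capture. The fallback changes how the methide is released. It sets out from 11: N-methylation with MeI in acetone at room temperature without added base should give (2S)-6-(trimethylammoniomethyl)-8-prenylhomoeriodictyol iodide F1. Stirring this salt with tert-butyl isocyanide and powdered NaHCO3 in MeCN at room temperature should let the 7-phenoxide expel trimethylamine, so that methide 13 is generated slowly and cold in the absence of a secondary amine and is trapped as before; the sequence comes back to the route at 16.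

Step 8. Hydride delivery to the C4 ketone may compete with reduction of the lactone, and borane species formed from the phenols may attack the prenyl double bond on prolonged exposure. The fallback gives up the differentiation of the two carbonyls. It sets out from 19: excess LiBH4 in THF at room temperature should reduce both to (2S)-6-(2-hydroxyethyl)-8-prenylhomoeriodictyol flavan-4-ol F2 (C4 epimers). Activated MnO2 in EtOAc at room temperature should then re-oxidise only the doubly oxygen-activated benzylic C4 carbinol, a benzylic alcohol oxidation that leaves the primary alcohol and the prenyl group alone; the sequence comes back to the route at 21.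

Step 3. The sigmatropic cascade may stop after the first shift by enolisation of the C6 dienone, or the Lewis acid may ionise the allylic ether, leading to regioisomer mixtures or loss of the prenyl group. The fallback replaces the rearrangement by direct C-alkylation. It sets out from 1: Friedel–Crafts prenylation with 2-methylbut-3-en-2-ol and BF3·OEt2 in 1,4-dioxane at room temperature is expected to give both ring A C-prenyl isomers. Chromatographic removal of (2S)-6-prenylhomoeriodictyol F3 then comes back to the route at 8, bypassing steps 1 to 4 at the cost of material.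

Further compounds
F1 | step 6 | (2S)-6-(trimethylammoniomethyl)-8-prenylhomoeriodictyol iodide | COc1cc([C@@H]2CC(=O)c3c(O)c(C[N+](C)(C)C)c(O)c(CC=C(C)C)c3O2)ccc1O.[I-]
F2 | step 8 | (2S)-6-(2-hydroxyethyl)-8-prenylhomoeriodictyol flavan-4-ol, C4 epimers | COc1cc([C@@H]2CC(O)c3c(O)c(CCO)c(O)c(CC=C(C)C)c3O2)ccc1O
F3 | step 3 | (2S)-6-prenylhomoeriodictyol | COc1cc([C@@H]2CC(=O)c3c(O)c(CC=C(C)C)c(O)cc3O2)ccc1O
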